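The runs stem from a simulated flask from invented constants, and the scatter is random.

Slowness is hard to find in the spring run: by 6.00 min the starting material has fallen to 75 %, and at 15.0 min it reads 73 %, flat within the scatter.

| flask | starting material | second substrate | solid reagent | remark | time |
|---|---|---|---|---|---|
| spring | 10 mM | 50 mM | 7.5 mM | run made earlier |  |
| flask | 10 mM | 50.0 mM | 15.0 mM |  | 50 min |

- spring (time / min: starting material / %, target / %, isomer of the product / %): 0.833: 93, 10, 0; 2.50: 80, 12, 5; 4.00: 81, 7, 11; 6.00: 75, 6, 18; 10.0: 76, 7, 17; 12.0: 71, 4, 21; 15.0: 73, 8, 18

(each reading ± 2 percentage points)

- given per volume of solution although it is solid: solid reagent
- what was read earlier has a scatter of 2 percentage points, one standard deviation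
- candidate steps: second substrate + coupling partner <-> second product; starting material + coupling partner <-> target; target <-> isomer of the product; solid reagent <-> coupling partner
- at the start none of the solid reagent is in solution
- the reaction counts as stopped when no species that holds the starting material changes by six tenths of a point or more over the second half of the time

- which holds at 50 min: what has brought the reaction to rest, or that it has not come to rest (for what has run out or reacted, a solid counts together with what of it has only dissolved) (forward and back rates have come level / the coupling partner has run out first / all of the starting material has reacted / it is still moving)
- part of the starting material gone at 50 min
- the target standing at 50 min, as a percentage of the starting material charged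
- the isomer of the product standing at 50 min, as a percentage of the starting material charged

Here is that run in slow motion. First, solid reagent dissolves as coupling partner and starting material takes it up: at 0.833 min the target reads 10 % and the isomer 0 %. In the middle, target passes into its isomer: at 6.00 min the isomer reads 18 % against 6 % of target. Then the readings stop moving, and I look for the crossing from kinetic to thermodynamic control.

The last four readings give 0.336 for what I call the hold, target plus isomer divided by starting material. Wherever the step from starting material to target and the step from target to isomer have both come level at one temperature, the hold is a constant times [coupling partner].

The spring run did not read [coupling partner], so it cannot separate a level stop from an exhausted partner. The steps are written both ways, so I commit to a level stop with some partner still dissolved. The new flask has twice the solid reagent. My assumption, which the spring run cannot test, is that [coupling partner] at rest grows in step with that charge; the hold then reaches 0.671, which means a conversion of 40.2 %.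

The forecast says the coupling partner has run out first, on the ground that the sharp stop “points to the coupling partner being used up”. It gives a conversion of 48 %, more than my figure, with 12 % of target and 35.5 % of isomer.

The flask ends thus: forward and back rates have come level, with conversion 48.4 %, target 11.0 % and isomer 37.5 %.

    second substrate + coupling partner ⇌ second product (K = 64.0 M⁻¹, k = 0.730 M⁻¹ s⁻¹)
    starting material + coupling partner ⇌ target (K = 78.1 M⁻¹, k = 6.06 M⁻¹ s⁻¹)
    target ⇌ isomer of the product (K = 3.41, k = 0.00768 s⁻¹)
    solid reagent ⇌ coupling partner, rate k4*(cs4 - [coupling partner]) while solid is left; crystals form when [coupling partner] > cs4 (solubility = 5.00 mM, k = 0.0135 s⁻¹)

At 50.0 min this flask still has 2.73 mM of coupling partner in solution. Its hold is 0.939, against the 0.671 I reckoned from the spring readings; divided by [coupling partner], this flask's hold gives 0.344 mM⁻¹. The flask charged with 60 mM of solid reagent has a hold of 1.72 on 5.00 mM of coupling partner, which makes 0.344 mM⁻¹.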